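## Structural features

Gnetucleistol F is a 2,3-dihydrobenzofuran: ring A is fused to a five-membered ether ring made of O1, C2, C3, C3a and C7a. C2 bears a 4-hydroxy-3,5-dimethoxyphenyl (syringyl) ring, C3 a hydroxymethyl group, C7 a methoxy group and C5 an (E)-2-(3,5-dihydroxyphenyl)ethenyl arm. The only stereocentres are the neighbouring C2 (R) and C3 (S), which stand trans on the ring. Fragile groups are the three phenols (oxidation), the electron-rich stilbene (hydrogenation, light, strong acid) and the C2–O1 bond, which is benzylic and para to oxygen, so it can ionise in acid or open to a para-quinone methide in base once the syringyl phenol is free. The real difficulty is the absolute configuration of C3, a benzylic CH with no handle other than its CH2OH group, together with the congested C2–C3 bond between two aryl-bearing carbons. C2 is easily re-formed and trans is the stable arrangement, so its configuration can follow from C3. The key step exploits C2 as a CH bound to C3, the syringyl ring and oxygen: it enters as a carbenoid carbon between C3 and boron, receives the syringyl ring from boron, and keeps a C–B bond that stands for the later C–O bond.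

## Logic of the disconnections

24 to 23: the three aryl O–Si bonds are cut. The phenols are kept masked until the end so that no phenoxide is present during olefination, and one fluoride treatment frees all of them without touching the stilbene or C2–O1. The forward step must be buffered so that the syringyl phenoxide does not open the ether ring.

23 to 18 and 22: the stilbene C=C bond is cut. This removes the resorcinol ring as an achiral unit and puts the only alkene-forming step after all hydrogenation. The forward step must be E-selective and tolerate a free primary alcohol and aryl silyl ethers.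

22 back to 19: the C–P bond, then the C–Br bond, then the two aryl O–Si bonds. Each is a standard benzylic or phenolic operation; the only demand is silylation of the phenols in preference to the benzylic alcohol.

18 to 16: the O1–C2 bond is cut and the aldehyde is masked as its acetal. A carbinol at C2 ionises because C2 is benzylic with a para oxygen, and the ring A phenol traps the cation. The bicyclic problem becomes an acyclic 1,2-diarylpropane-1,3-diol in which only C3 needs absolute control. The forward step needs acid strong enough to ionise C2 without cleaving the aryl silyl ether, and closure faster than elimination or loss of formaldehyde.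

16 to 15 to 14: the C2–O bond is traced back to a C–B bond and the two free hydroxyls to benzyl ethers. Oxidation of C–B is reliable and retentive, and benzyl ethers suit the organometallic steps. Hydrogenolysis is placed before the oxidation, when no benzylic C–O bond is present.

14 to 9, 11 and a one-carbon carbenoid: the C2–C3 and C2–aryl bonds are cut. Two of the three carbon substituents of C2 are attached in one flask and the syringyl ring arrives as a simple aryl bromide. The forward step needs 1,2-migration of a hindered secondary benzylic carbon to outrun β-elimination of benzyloxide.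

9 to 6, 3 and a second one-carbon carbenoid: the C3–CH2 and C3–aryl bonds are cut. The same operation one carbon earlier sets C3 under control of the diol and reduces the problem to an alkoxymethyl boronate and an aryl iodide. The forward step needs an ortho-substituted aryl nucleophile to displace a chloride that has a benzyloxy group on the next carbon.

6 to 4 and 5; 3 to 2 to 1; 11 to 10: B–O, acetal C–O, O–benzyl and O–Si bonds are cut, all protecting-group or ester-exchange operations on commercial materials.

## Other disconnections considered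

Alternative 1: The O1–C2 bond is cut at the C–H oxidation level. Forward, the diarylpropanol A1 is electrolysed at a graphite anode in hexafluoroisopropanol with Bu4NBF4; the syringyl phenol gives the para-quinone methide A2 and the ring A phenol adds to C2 to give A3. In its favour: no leaving group is installed and removed at C2, no phenol needs protection, and the bromide allows a Mizoroki–Heck end-game. On these points it is better than the chosen plan in step count around the ring closure. The trans outcome arises as in step 9, so the two are equal there. Against it: A1 must already carry the CH(CH2OH) centre in enantiopure form, which the electrolysis does not provide. A3 still has the oxidisable syringyl phenol and a benzylic C–H, so over-oxidation to a benzofuran or to oligomers is a real risk. The ring A phenol can also be oxidised. The chosen plan is longer but sets C3 by a predictable auxiliary and closes the ring by plain ionisation of an alcohol.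

Alternative 2: The C2–C3 and O1–C2 bonds are cut together. Forward, KOtBu releases the ortho-quinone methide A5 from sulfone A4, the ylide from the chiral sulfonium salt A6 adds to the exocyclic carbon (C3), and the phenoxide displaces the sulfide at C2 to give A7. In its favour: both ring bonds and both stereocentres form in one convergent step, which is better than the chosen plan in convergence and step count. The trans preference of such annulations is equal to that of step 9. Against it: absolute control must come from a stoichiometric chiral sulfide acting on a transient intermediate. The ylide is semi-stabilised and electron rich, so betaine formation may be reversible and erode enantioselectivity. A5 bears an alkyl group with a β-silyloxy substituent and can tautomerise to a vinylphenol or lose silanolate. The chosen plan is longer, but the sense and level of control at C3 are easier to predict.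

Alternative 3: The O1–C2 and C3–carbonyl bonds are cut at the benzofuran oxidation level. Forward, alkynylphenol A8 is treated with PdCl2 (divalent palladium), CuCl2 (which returns zerovalent palladium to the divalent state) and NaOAc under CO in methanol; oxypalladation and methoxycarbonylation give A9. In its favour: flat, robust chemistry that builds the furan ring and the C3 carbon substituent in one step from a Sonogashira product; up to A9 it is shorter and easier to scale than the chosen plan. Against it: no stereocentre is formed. Both must come from asymmetric reduction of a tetrasubstituted C2=C3 bond inside an aromatic furan. Syn hydrogenation would give the cis ester A10, which must be epimerised at C3 to the trans ester A11 and then reduced, and the aryl bromide may be lost under H2. The trans outcome by equilibration is equal to step 9, but absolute control is deferred to the hardest step, whereas the chosen plan sets C3 early.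

Key step: step 6

Remarks on the chemistry (assumptions):
- The auxiliary must be the (R,R) enantiomer of 1,2-dicyclohexylethane-1,2-diol (DICHED). With C2-symmetric (R,R)-diols of this family the chloro boronate formed is (αS) (Cl > C > B), and a Grignard reagent displaces the chloride with inversion. With the alkoxymethyl group on boron first and the ring A aryl group second, this gives C3 as in the target. The (S,S) diol would give the mirror image at both new carbons in this order of bond formation.
- The chloro boronates 7 and 12 are not benzylic: the aryl group is absent or sits on the neighbouring carbon. Chloride-induced epimerisation is therefore less of a threat than for α-chlorobenzyl boronates.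
- The oxygen placed on C2 by C–B oxidation is not O1. O1 is the phenolic oxygen of ring A, and ring closure goes through a benzylic cation at C2 with loss of that hydroxyl as water. The final configuration of C2 is therefore fixed in step 9 under control of C3, and the enantiomeric purity of the target rests on C3 alone. The configuration of C2 in 14 comes from the auxiliary at no extra cost and gives a single diastereomer to carry through steps 7 and 8.
- Potassium (benzyloxymethyl)trifluoroborate and both enantiomers of DICHED are taken to be commercial.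

Step 1
Reactants: 1 5-iodovanillin
Product: 2 4-(benzyloxy)-3-iodo-5-methoxybenzaldehyde
Conditions: BnBr, K2CO3, DMF, 60 °C
Reagents that add atoms: benzyl bromide, BrCc1ccccc1
Why: Williamson ether synthesis on the phenoxide; the benzyl ether withstands the organometallic steps and is removed later by hydrogenolysis.

Step 2
Reactants: 2 4-(benzyloxy)-3-iodo-5-methoxybenzaldehyde
Product: 3 2-[4-(benzyloxy)-3-iodo-5-methoxyphenyl]-1,3-dioxolane
Conditions: ethylene glycol, TsOH (cat.), toluene, reflux, Dean–Stark
Reagents that add atoms: ethylene glycol, OCCO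
Why: Acid-catalysed acetalisation with removal of water; the dioxolane masks the aldehyde against the Grignard and carbenoid reagents.

Step 3
Reactants: 4 potassium (benzyloxymethyl)trifluoroborate; 5 (1R,2R)-1,2-dicyclohexylethane-1,2-diol
Product: 6 (4R,5R)-2-[(benzyloxy)methyl]-4,5-dicyclohexyl-1,3,2-dioxaborolane
Conditions: Me3SiCl, MeCN, 0 °C → rt
Reagents that add atoms: none
Why: Fluoride abstraction by the chlorosilane exposes tricoordinate boron, which the diol esterifies (conversion of a trifluoroborate into a boronic ester); the diol stereocentres are untouched.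

Step 4
Reactants: 6 (4R,5R)-2-[(benzyloxy)methyl]-4,5-dicyclohexyl-1,3,2-dioxaborolane; 3 2-[4-(benzyloxy)-3-iodo-5-methoxyphenyl]-1,3-dioxolane
Product: 9 (4R,5R)-2-{(1S)-2-(benzyloxy)-1-[2-(benzyloxy)-5-(1,3-dioxolan-2-yl)-3-methoxyphenyl]ethyl}-4,5-dicyclohexyl-1,3,2-dioxaborolane, via alpha-chloro boronate 7 (not isolated), via arylmagnesium chloride 8 (not isolated)
Conditions: CH2Cl2, n-BuLi, THF, −100 °C; ZnCl2, → rt; then 3/iPrMgCl·LiCl (THF, −20 °C), −78 °C → rt
Reagents that add atoms: dichloromethane, ClCCl (used as dichloromethyllithium, [Li]C(Cl)Cl)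
Why: Matteson homologation then Grignard substitution: the benzyloxymethyl group migrates to the carbenoid carbon with loss of the chloride selected by the (R,R)-diol, giving (S)-7, and the aryl group from iodine–magnesium exchange then shifts from boron with inversion, setting C3 as (S); alkoxymethyl boronates and Grignard displacement of chlorides with an oxygen on the next carbon are established for this reaction type.

Step 5
Reactants: 10 4-bromo-2,6-dimethoxyphenol
Product: 11 (4-bromo-2,6-dimethoxyphenoxy)triisopropylsilane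
Conditions: TIPSCl, imidazole, DMF, 40 °C
Reagents that add atoms: chlorotriisopropylsilane, CC(C)[Si](Cl)(C(C)C)C(C)C
Why: Silylation of the phenol; the bulky silyl ether survives magnesium insertion, base and acid and falls only to fluoride.

Step 6
Reactants: 9 (4R,5R)-2-{(1S)-2-(benzyloxy)-1-[2-(benzyloxy)-5-(1,3-dioxolan-2-yl)-3-methoxyphenyl]ethyl}-4,5-dicyclohexyl-1,3,2-dioxaborolane; 11 (4-bromo-2,6-dimethoxyphenoxy)triisopropylsilane
Product: 14 (4R,5R)-2-{(1R,2S)-3-(benzyloxy)-2-[2-(benzyloxy)-5-(1,3-dioxolan-2-yl)-3-methoxyphenyl]-1-[3,5-dimethoxy-4-(triisopropylsilyloxy)phenyl]propyl}-4,5-dicyclohexyl-1,3,2-dioxaborolane, via alpha-chloro boronate 12 (not isolated), via arylmagnesium bromide 13 (not isolated)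
Conditions: CH2Cl2, n-BuLi, THF, −100 °C; ZnCl2, → rt; then 11/Mg, LiCl (THF, rt → 40 °C), −78 °C → rt
Reagents that add atoms: dichloromethane, ClCCl (used as dichloromethyllithium, [Li]C(Cl)Cl)
Why: LiCHCl2 adds to the boron of 9 to give a tetracoordinate ate complex; ZnCl2 binds the less hindered ring oxygen and one chloride, and C3 migrates from boron to the carbenoid carbon with retention while that chloride leaves, giving 12 (C2–C3 bond). The arylmagnesium bromide 13 then adds to boron and the syringyl group shifts to the chloride-bearing carbon with inversion (C2–aryl bond). The closest known reaction type is the homologation of chiral diol boronic esters with dichloromethyllithium followed by Grignard displacement of the α-chloride, including substrates with an oxygen substituent on the β carbon; no ring is closed. The new stereocentre (C1 of the propyl chain, the later C2) is controlled by the (R,R)-diol, which decides which chloride is lost [(S) in 12], and by the invertive aryl shift [(R) in 14]; C3 is not touched. The step needs migration to outrun β-elimination of benzyloxide from the ate complex of 9; forming the complex at −100 °C and keeping ZnCl2 on the boronate oxygen and the leaving chloride should secure this. It also needs 12 to keep its configuration; 12 is a secondary alkyl chloride, not a benzylic one, and ZnCl2 ties up free chloride. An excess of 13 compensates for transmetalation to zinc. Because C2 is re-formed in step 9, a shortfall in selectivity at this carbon would not reach the target.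

Step 7
Reactants: 14 (4R,5R)-2-{(1R,2S)-3-(benzyloxy)-2-[2-(benzyloxy)-5-(1,3-dioxolan-2-yl)-3-methoxyphenyl]-1-[3,5-dimethoxy-4-(triisopropylsilyloxy)phenyl]propyl}-4,5-dicyclohexyl-1,3,2-dioxaborolane
Product: 15 (4R,5R)-2-{(1R,2S)-2-[5-(1,3-dioxolan-2-yl)-2-hydroxy-3-methoxyphenyl]-3-hydroxy-1-[3,5-dimethoxy-4-(triisopropylsilyloxy)phenyl]propyl}-4,5-dicyclohexyl-1,3,2-dioxaborolane
Conditions: H2 (1 atm), 10% Pd/C, EtOAc/EtOH, rt
Reagents that add atoms: none
Why: Hydrogenolysis of the aryl and alkyl benzyl ethers under neutral conditions; at this stage C2 carries boron, not oxygen, so no benzylic C–O bond can be cleaved, and the acetal, silyl ether and C–B bond are inert.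

Step 8
Reactants: 15 (4R,5R)-2-{(1R,2S)-2-[5-(1,3-dioxolan-2-yl)-2-hydroxy-3-methoxyphenyl]-3-hydroxy-1-[3,5-dimethoxy-4-(triisopropylsilyloxy)phenyl]propyl}-4,5-dicyclohexyl-1,3,2-dioxaborolane
Product: 16 (1R,2S)-2-[5-(1,3-dioxolan-2-yl)-2-hydroxy-3-methoxyphenyl]-1-[3,5-dimethoxy-4-(triisopropylsilyloxy)phenyl]propane-1,3-diol
Conditions: 30% H2O2, NaOH (2 M aq), THF, 0 °C → rt
Reagents that add atoms: hydrogen peroxide, OO
Why: Oxidation of the C–B bond by hydroperoxide through a 1,2-shift from boron to oxygen with retention; the diol auxiliary is released and can be recovered, and the acetal is stable to base.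

Step 9
Reactants: 16 (1R,2S)-2-[5-(1,3-dioxolan-2-yl)-2-hydroxy-3-methoxyphenyl]-1-[3,5-dimethoxy-4-(triisopropylsilyloxy)phenyl]propane-1,3-diol
Product: 18 (2R,3S)-2-[3,5-dimethoxy-4-(triisopropylsilyloxy)phenyl]-3-(hydroxymethyl)-7-methoxy-2,3-dihydro-1-benzofuran-5-carbaldehyde, via open-chain aldehyde 17 (not isolated)
Conditions: HCl (2 M aq), THF, rt → 50 °C
Reagents that add atoms: water, O
Why: Acetal hydrolysis, then acid-catalysed SN1 cyclisation: the C2 carbinol ionises to a benzylic cation stabilised by the para oxygen and the ring A phenol closes the five-membered ring (5-exo attack on the planar cation); the aryl group settles trans to the hydroxymethyl group under kinetic and thermodynamic control by C3, as in known acid closures of 1-aryl-2-(2-hydroxyaryl)propane-1,3-diols.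

Step 10
Reactants: 19 3,5-dihydroxybenzyl alcohol
Product: 20 [3,5-bis(triisopropylsilyloxy)phenyl]methanol
Conditions: NaH (2.0 equiv), DMF, 0 °C; TIPSCl (2.0 equiv), 0 °C → rt
Reagents that add atoms: chlorotriisopropylsilane, CC(C)[Si](Cl)(C(C)C)C(C)C
Why: Two equivalents of base form only the two phenoxides (about six pKa units more acidic than the alcohol), and these are silylated while the neutral benzylic alcohol is left.

Step 11
Reactants: 20 [3,5-bis(triisopropylsilyloxy)phenyl]methanol
Product: 21 1-(bromomethyl)-3,5-bis(triisopropylsilyloxy)benzene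
Conditions: CBr4, PPh3, CH2Cl2, 0 °C
Reagents that add atoms: tetrabromomethane, BrC(Br)(Br)Br
Why: Appel bromination of the benzylic alcohol under neutral conditions that leave the aryl silyl ethers intact.

Step 12
Reactants: 21 1-(bromomethyl)-3,5-bis(triisopropylsilyloxy)benzene
Product: 22 diethyl {[3,5-bis(triisopropylsilyloxy)phenyl]methyl}phosphonate
Conditions: P(OEt)3 (neat), 130 °C
Reagents that add atoms: triethyl phosphite, CCOP(OCC)OCC
Why: Michaelis–Arbuzov reaction of a reactive benzylic bromide; bromoethane distils off and drives the reaction.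

Step 13
Reactants: 18 (2R,3S)-2-[3,5-dimethoxy-4-(triisopropylsilyloxy)phenyl]-3-(hydroxymethyl)-7-methoxy-2,3-dihydro-1-benzofuran-5-carbaldehyde; 22 diethyl {[3,5-bis(triisopropylsilyloxy)phenyl]methyl}phosphonate
Product: 23 {(2R,3S)-5-{(E)-2-[3,5-bis(triisopropylsilyloxy)phenyl]ethenyl}-2-[3,5-dimethoxy-4-(triisopropylsilyloxy)phenyl]-7-methoxy-2,3-dihydro-1-benzofuran-3-yl}methanol
Conditions: 22 (2.5 equiv), NaN(SiMe3)2 (2.4 equiv), THF, −78 °C; then 18, −78 °C → rt
Reagents that add atoms: none
Why: Horner–Wadsworth–Emmons olefination of an aryl aldehyde with a benzylic phosphonate anion, which should give the E-stilbene; one equivalent of anion is spent on the primary alcohol, and the bulky silyl ethers and the non-nucleophilic amide base limit silyl transfer.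

Step 14
Reactants: 23 {(2R,3S)-5-{(E)-2-[3,5-bis(triisopropylsilyloxy)phenyl]ethenyl}-2-[3,5-dimethoxy-4-(triisopropylsilyloxy)phenyl]-7-methoxy-2,3-dihydro-1-benzofuran-3-yl}methanol
Product: 24 gnetucleistol F
Conditions: Bu4NF, AcOH, THF, 0 °C, dark, argon
Reagents that add atoms: none
Why: Fluoride cleaves the three aryl O–Si bonds; acetic acid keeps the phenols protonated so that the syringyl phenoxide cannot open the ether ring, and light is excluded to keep the alkene E.

Compound list
1 | 5-iodovanillin | COc1cc(C=O)cc(I)c1O | starting material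
2 | 4-(benzyloxy)-3-iodo-5-methoxybenzaldehyde | COc1cc(C=O)cc(I)c1OCc1ccccc1 | intermediate
3 | 2-[4-(benzyloxy)-3-iodo-5-methoxyphenyl]-1,3-dioxolane | COc1cc(C2OCCO2)cc(I)c1OCc1ccccc1 | intermediate
4 | potassium (benzyloxymethyl)trifluoroborate | [K+].F[B-](F)(F)COCc1ccccc1 | starting material
5 | (1R,2R)-1,2-dicyclohexylethane-1,2-diol | O[C@H](C1CCCCC1)[C@H](O)C1CCCCC1 | starting material
6 | (4R,5R)-2-[(benzyloxy)methyl]-4,5-dicyclohexyl-1,3,2-dioxaborolane | B1(O[C@H](C2CCCCC2)[C@@H](C2CCCCC2)O1)COCc1ccccc1 | intermediate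
7 | (4R,5R)-2-[(1S)-2-(benzyloxy)-1-chloroethyl]-4,5-dicyclohexyl-1,3,2-dioxaborolane | Cl[C@H](COCc1ccccc1)B1O[C@H](C2CCCCC2)[C@@H](C2CCCCC2)O1 | intermediate (not isolated)
8 | [2-(benzyloxy)-5-(1,3-dioxolan-2-yl)-3-methoxyphenyl]magnesium chloride (LiCl complex) | COc1cc(C2OCCO2)cc([Mg]Cl)c1OCc1ccccc1 | intermediate (not isolated)
9 | (4R,5R)-2-{(1S)-2-(benzyloxy)-1-[2-(benzyloxy)-5-(1,3-dioxolan-2-yl)-3-methoxyphenyl]ethyl}-4,5-dicyclohexyl-1,3,2-dioxaborolane | B1(O[C@H](C2CCCCC2)[C@@H](C2CCCCC2)O1)[C@H](COCc1ccccc1)c1cc(C2OCCO2)cc(OC)c1OCc1ccccc1 | intermediate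
10 | 4-bromo-2,6-dimethoxyphenol | COc1cc(Br)cc(OC)c1O | starting material
11 | (4-bromo-2,6-dimethoxyphenoxy)triisopropylsilane | COc1cc(Br)cc(OC)c1O[Si](C(C)C)(C(C)C)C(C)C | intermediate
12 | (4R,5R)-2-{(1S,2S)-3-(benzyloxy)-2-[2-(benzyloxy)-5-(1,3-dioxolan-2-yl)-3-methoxyphenyl]-1-chloropropyl}-4,5-dicyclohexyl-1,3,2-dioxaborolane | Cl[C@@H](B1O[C@H](C2CCCCC2)[C@@H](C2CCCCC2)O1)[C@H](COCc1ccccc1)c1cc(C2OCCO2)cc(OC)c1OCc1ccccc1 | intermediate (not isolated)
13 | [3,5-dimethoxy-4-(triisopropylsilyloxy)phenyl]magnesium bromide | COc1cc([Mg]Br)cc(OC)c1O[Si](C(C)C)(C(C)C)C(C)C | intermediate (not isolated)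
14 | (4R,5R)-2-{(1R,2S)-3-(benzyloxy)-2-[2-(benzyloxy)-5-(1,3-dioxolan-2-yl)-3-methoxyphenyl]-1-[3,5-dimethoxy-4-(triisopropylsilyloxy)phenyl]propyl}-4,5-dicyclohexyl-1,3,2-dioxaborolane | COc1cc([C@H](B2O[C@H](C3CCCCC3)[C@@H](C3CCCCC3)O2)[C@H](COCc2ccccc2)c2cc(C3OCCO3)cc(OC)c2OCc2ccccc2)cc(OC)c1O[Si](C(C)C)(C(C)C)C(C)C | intermediate
15 | (4R,5R)-2-{(1R,2S)-2-[5-(1,3-dioxolan-2-yl)-2-hydroxy-3-methoxyphenyl]-3-hydroxy-1-[3,5-dimethoxy-4-(triisopropylsilyloxy)phenyl]propyl}-4,5-dicyclohexyl-1,3,2-dioxaborolane | COc1cc([C@H](B2O[C@H](C3CCCCC3)[C@@H](C3CCCCC3)O2)[C@H](CO)c2cc(C3OCCO3)cc(OC)c2O)cc(OC)c1O[Si](C(C)C)(C(C)C)C(C)C | intermediate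
16 | (1R,2S)-2-[5-(1,3-dioxolan-2-yl)-2-hydroxy-3-methoxyphenyl]-1-[3,5-dimethoxy-4-(triisopropylsilyloxy)phenyl]propane-1,3-diol | COc1cc([C@H](O)[C@H](CO)c2cc(C3OCCO3)cc(OC)c2O)cc(OC)c1O[Si](C(C)C)(C(C)C)C(C)C | intermediate
17 | 3-{(1R,2S)-1,3-dihydroxy-1-[3,5-dimethoxy-4-(triisopropylsilyloxy)phenyl]propan-2-yl}-4-hydroxy-5-methoxybenzaldehyde | COc1cc([C@H](O)[C@H](CO)c2cc(C=O)cc(OC)c2O)cc(OC)c1O[Si](C(C)C)(C(C)C)C(C)C | intermediate (not isolated)
18 | (2R,3S)-2-[3,5-dimethoxy-4-(triisopropylsilyloxy)phenyl]-3-(hydroxymethyl)-7-methoxy-2,3-dihydro-1-benzofuran-5-carbaldehyde | COc1cc([C@@H]2Oc3c(OC)cc(C=O)cc3[C@H]2CO)cc(OC)c1O[Si](C(C)C)(C(C)C)C(C)C | intermediate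
19 | 3,5-dihydroxybenzyl alcohol | OCc1cc(O)cc(O)c1 | starting material
20 | [3,5-bis(triisopropylsilyloxy)phenyl]methanol | OCc1cc(O[Si](C(C)C)(C(C)C)C(C)C)cc(O[Si](C(C)C)(C(C)C)C(C)C)c1 | intermediate
21 | 1-(bromomethyl)-3,5-bis(triisopropylsilyloxy)benzene | BrCc1cc(O[Si](C(C)C)(C(C)C)C(C)C)cc(O[Si](C(C)C)(C(C)C)C(C)C)c1 | intermediate
22 | diethyl {[3,5-bis(triisopropylsilyloxy)phenyl]methyl}phosphonate | CCOP(=O)(Cc1cc(O[Si](C(C)C)(C(C)C)C(C)C)cc(O[Si](C(C)C)(C(C)C)C(C)C)c1)OCC | intermediate
23 | {(2R,3S)-5-{(E)-2-[3,5-bis(triisopropylsilyloxy)phenyl]ethenyl}-2-[3,5-dimethoxy-4-(triisopropylsilyloxy)phenyl]-7-methoxy-2,3-dihydro-1-benzofuran-3-yl}methanol | COc1cc([C@@H]2Oc3c(OC)cc(/C=C/c4cc(O[Si](C(C)C)(C(C)C)C(C)C)cc(O[Si](C(C)C)(C(C)C)C(C)C)c4)cc3[C@H]2CO)cc(OC)c1O[Si](C(C)C)(C(C)C)C(C)C | intermediate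
24 | gnetucleistol F | COc1cc([C@@H]2Oc3c(OC)cc(/C=C/c4cc(O)cc(O)c4)cc3[C@H]2CO)cc(OC)c1O | target

Total step count: 14. Longest linear sequence: 9 steps (steps 1, 2, 4, 6, 7, 8, 9, 13, 14).

Steps least certain to work

Step 6 (key step). The ate complex of 9 has boron and a benzyloxy group on neighbouring carbons, so β-elimination to a styrene may compete with migration of the hindered secondary benzylic carbon. Ate-complex formation at this congested boron may be slow, and part of the aryl Grignard reagent may be lost to zinc. Fallback (sets out from 9, returns at 14): the one-carbon unit and the syringyl ring are brought in together by lithiation–borylation. Grignard reagent 13 and paraformaldehyde give [3,5-dimethoxy-4-(triisopropylsilyloxy)phenyl]methanol F1, which N,N-diisopropylcarbamoyl chloride and NaH convert into the benzylic N,N-diisopropylcarbamate F2. s-BuLi/TMEDA at −78 °C gives the α-lithiated carbamate F3, which adds to the boron of 9; on warming with MgBr2·OEt2, C3 migrates with loss of the carbamate. No Lewis acid is present while the ate complex forms and no aryl group has to be transferred from a metal. The auxiliary is not expected to control the new centre well here, so 14 would be separated by chromatography from its C1 epimer F4, a diastereomer.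

Step 4. The ortho-substituted aryl reagent 8 may add slowly to the boron of 7, and the ate complex, which has a benzyloxy group next to the chloride-bearing carbon, may eliminate instead of rearranging. Fallback (sets out from 8, returns at 18): the two substituents of C3 are introduced in the opposite order on the enantiomeric diol, which gives the same configuration at C3. Reagent 8 and B(OMe)3 give the arylboronic acid F5, which is esterified with (1S,2S)-1,2-dicyclohexylethane-1,2-diol to the aryl boronate F6. LiCHCl2/ZnCl2 gives the (R)-α-chlorobenzyl boronate F7, used at once because benzylic chlorides of this kind epimerise. [(Benzyloxy)methyl]magnesium chloride F8, made from benzyl chloromethyl ether and Mg, then displaces the chloride to give the (4S,5S) diastereomer of 9, F9. F9 replaces 9 in steps 6 to 8, which give in turn the chloro boronate F10, the arylated boronate F11, the debenzylated boronate F12 and the (1S,2S)-diol F13. Step 9 then takes F13 through the aldehyde F14 to 18, because the cation at C2 erases the difference at that carbon.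

Step 9. The para silyloxy group is twisted out of conjugation by its two methoxy neighbours, so ionisation at C2 may be slow. Loss of water to a C2=C3 alkene, a hydride shift from C3 or loss of formaldehyde would then compete and would destroy or scramble C3; prolonged heating in acid could also cleave the silyl ether. Fallback (sets out from 16, returns at 18): the closure is run through the para-quinone methide manifold, which needs only very mild acid. Bu4NF removes the silyl group from 16 to give the phenolic triol F15. Dilute aqueous HCl in THF at rt hydrolyses the acetal to the open-chain phenolic aldehyde F16 (not isolated) and closes the ring to (2R,3S)-2-(4-hydroxy-3,5-dimethoxyphenyl)-3-(hydroxymethyl)-7-methoxy-2,3-dihydro-1-benzofuran-5-carbaldehyde F17. The phenol alone is then silylated as its phenoxide (1,8-diazabicyclo[5.4.0]undec-7-ene, TIPSCl, CH2Cl2) to give 18.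

Step 13. The primary alkoxide consumes phosphonate anion, and the hindered, semi-stabilised anion may add slowly to the electron-rich aldehyde. Prolonged exposure to base could transfer silyl groups or open the ether ring. Fallback (sets out from 18, returns at 23): the alkene is made by a Mizoroki–Heck reaction instead. Wittig methylenation of 18 (Ph3PCH3Br, NaN(SiMe3)2, THF, 0 °C) gives the 5-ethenyl dihydrobenzofuran F18. Coupling of F18 with 1-bromo-3,5-bis(triisopropylsilyloxy)benzene F19 (from 5-bromoresorcinol and TIPSCl) using Pd(OAc)2, P(o-tol)3 and Et3N in DMF at 100 °C should give the E-stilbene 23.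

Further compounds
F1 | step 6 | [3,5-dimethoxy-4-(triisopropylsilyloxy)phenyl]methanol | COc1cc(CO)cc(OC)c1O[Si](C(C)C)(C(C)C)C(C)C
F2 | step 6 | 3,5-dimethoxy-4-(triisopropylsilyloxy)benzyl N,N-diisopropylcarbamate | COc1cc(COC(=O)N(C(C)C)C(C)C)cc(OC)c1O[Si](C(C)C)(C(C)C)C(C)C
F3 | step 6 | alpha-lithiated 3,5-dimethoxy-4-(triisopropylsilyloxy)benzyl N,N-diisopropylcarbamate | COc1cc(C([Li])OC(=O)N(C(C)C)C(C)C)cc(OC)c1O[Si](C(C)C)(C(C)C)C(C)C
F4 | step 6 | (4R,5R)-2-{(1S,2S)-3-(benzyloxy)-2-[2-(benzyloxy)-5-(1,3-dioxolan-2-yl)-3-methoxyphenyl]-1-[3,5-dimethoxy-4-(triisopropylsilyloxy)phenyl]propyl}-4,5-dicyclohexyl-1,3,2-dioxaborolane | COc1cc([C@@H](B2O[C@H](C3CCCCC3)[C@@H](C3CCCCC3)O2)[C@H](COCc2ccccc2)c2cc(C3OCCO3)cc(OC)c2OCc2ccccc2)cc(OC)c1O[Si](C(C)C)(C(C)C)C(C)C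
F5 | step 4 | [2-(benzyloxy)-5-(1,3-dioxolan-2-yl)-3-methoxyphenyl]boronic acid | COc1cc(C2OCCO2)cc(B(O)O)c1OCc1ccccc1
F6 | step 4 | (4S,5S)-2-[2-(benzyloxy)-5-(1,3-dioxolan-2-yl)-3-methoxyphenyl]-4,5-dicyclohexyl-1,3,2-dioxaborolane | COc1cc(C2OCCO2)cc(B2O[C@@H](C3CCCCC3)[C@H](C3CCCCC3)O2)c1OCc1ccccc1
F7 | step 4 | (4S,5S)-2-{(R)-[2-(benzyloxy)-5-(1,3-dioxolan-2-yl)-3-methoxyphenyl](chloro)methyl}-4,5-dicyclohexyl-1,3,2-dioxaborolane | Cl[C@H](B1O[C@@H](C2CCCCC2)[C@H](C2CCCCC2)O1)c1cc(C2OCCO2)cc(OC)c1OCc1ccccc1
F8 | step 4 | [(benzyloxy)methyl]magnesium chloride | Cl[Mg]COCc1ccccc1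
F9 | step 4 | (4S,5S)-2-{(1S)-2-(benzyloxy)-1-[2-(benzyloxy)-5-(1,3-dioxolan-2-yl)-3-methoxyphenyl]ethyl}-4,5-dicyclohexyl-1,3,2-dioxaborolane | B1(O[C@@H](C2CCCCC2)[C@H](C2CCCCC2)O1)[C@H](COCc1ccccc1)c1cc(C2OCCO2)cc(OC)c1OCc1ccccc1
F10 | step 4 | (4S,5S)-2-{(1R,2S)-3-(benzyloxy)-2-[2-(benzyloxy)-5-(1,3-dioxolan-2-yl)-3-methoxyphenyl]-1-chloropropyl}-4,5-dicyclohexyl-1,3,2-dioxaborolane | Cl[C@H](B1O[C@@H](C2CCCCC2)[C@H](C2CCCCC2)O1)[C@H](COCc1ccccc1)c1cc(C2OCCO2)cc(OC)c1OCc1ccccc1
F11 | step 4 | (4S,5S)-2-{(1S,2S)-3-(benzyloxy)-2-[2-(benzyloxy)-5-(1,3-dioxolan-2-yl)-3-methoxyphenyl]-1-[3,5-dimethoxy-4-(triisopropylsilyloxy)phenyl]propyl}-4,5-dicyclohexyl-1,3,2-dioxaborolane | COc1cc([C@@H](B2O[C@@H](C3CCCCC3)[C@H](C3CCCCC3)O2)[C@H](COCc2ccccc2)c2cc(C3OCCO3)cc(OC)c2OCc2ccccc2)cc(OC)c1O[Si](C(C)C)(C(C)C)C(C)C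
F12 | step 4 | (4S,5S)-2-{(1S,2S)-2-[5-(1,3-dioxolan-2-yl)-2-hydroxy-3-methoxyphenyl]-3-hydroxy-1-[3,5-dimethoxy-4-(triisopropylsilyloxy)phenyl]propyl}-4,5-dicyclohexyl-1,3,2-dioxaborolane | COc1cc([C@@H](B2O[C@@H](C3CCCCC3)[C@H](C3CCCCC3)O2)[C@H](CO)c2cc(C3OCCO3)cc(OC)c2O)cc(OC)c1O[Si](C(C)C)(C(C)C)C(C)C
F13 | step 4 | (1S,2S)-2-[5-(1,3-dioxolan-2-yl)-2-hydroxy-3-methoxyphenyl]-1-[3,5-dimethoxy-4-(triisopropylsilyloxy)phenyl]propane-1,3-diol | COc1cc([C@@H](O)[C@H](CO)c2cc(C3OCCO3)cc(OC)c2O)cc(OC)c1O[Si](C(C)C)(C(C)C)C(C)C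
F14 | step 4 | 3-{(1S,2S)-1,3-dihydroxy-1-[3,5-dimethoxy-4-(triisopropylsilyloxy)phenyl]propan-2-yl}-4-hydroxy-5-methoxybenzaldehyde | COc1cc([C@@H](O)[C@H](CO)c2cc(C=O)cc(OC)c2O)cc(OC)c1O[Si](C(C)C)(C(C)C)C(C)C
F15 | step 9 | (1R,2S)-2-[5-(1,3-dioxolan-2-yl)-2-hydroxy-3-methoxyphenyl]-1-(4-hydroxy-3,5-dimethoxyphenyl)propane-1,3-diol | COc1cc([C@H](O)[C@H](CO)c2cc(C3OCCO3)cc(OC)c2O)cc(OC)c1O
F16 | step 9 | 3-[(1R,2S)-1,3-dihydroxy-1-(4-hydroxy-3,5-dimethoxyphenyl)propan-2-yl]-4-hydroxy-5-methoxybenzaldehyde | COc1cc([C@H](O)[C@H](CO)c2cc(C=O)cc(OC)c2O)cc(OC)c1O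
F17 | step 9 | (2R,3S)-2-(4-hydroxy-3,5-dimethoxyphenyl)-3-(hydroxymethyl)-7-methoxy-2,3-dihydro-1-benzofuran-5-carbaldehyde | COc1cc([C@@H]2Oc3c(OC)cc(C=O)cc3[C@H]2CO)cc(OC)c1O
F18 | step 13 | {(2R,3S)-2-[3,5-dimethoxy-4-(triisopropylsilyloxy)phenyl]-5-ethenyl-7-methoxy-2,3-dihydro-1-benzofuran-3-yl}methanol | COc1cc([C@@H]2Oc3c(OC)cc(C=C)cc3[C@H]2CO)cc(OC)c1O[Si](C(C)C)(C(C)C)C(C)C
F19 | step 13 | 1-bromo-3,5-bis(triisopropylsilyloxy)benzene | Brc1cc(O[Si](C(C)C)(C(C)C)C(C)C)cc(O[Si](C(C)C)(C(C)C)C(C)C)c1
A1 | alternative 1 | (2S)-2-(5-bromo-2-hydroxy-3-methoxyphenyl)-3-(4-hydroxy-3,5-dimethoxyphenyl)propan-1-ol | COc1cc(C[C@H](CO)c2cc(Br)cc(OC)c2O)cc(OC)c1O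
A2 | alternative 1 | 4-[(2S)-2-(5-bromo-2-hydroxy-3-methoxyphenyl)-3-hydroxypropylidene]-2,6-dimethoxycyclohexa-2,5-dien-1-one | COC1=CC(=C[C@H](CO)c2cc(Br)cc(OC)c2O)C=C(OC)C1=O
A3 | alternative 1 | (2R,3S)-5-bromo-2-(4-hydroxy-3,5-dimethoxyphenyl)-3-(hydroxymethyl)-7-methoxy-2,3-dihydrobenzofuran | COc1cc([C@@H]2Oc3c(OC)cc(Br)cc3[C@H]2CO)cc(OC)c1O
A4 | alternative 2 | 4-bromo-2-[2-(tert-butyldimethylsilyloxy)-1-(4-methylbenzenesulfonyl)ethyl]-6-methoxyphenol (racemic) | COc1cc(Br)cc(C(CO[Si](C)(C)C(C)(C)C)S(=O)(=O)c2ccc(C)cc2)c1O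
A5 | alternative 2 | 4-bromo-6-[2-(tert-butyldimethylsilyloxy)ethylidene]-2-methoxycyclohexa-2,4-dien-1-one | COC1=CC(Br)=CC(=CCO[Si](C)(C)C(C)(C)C)C1=O
A6 | alternative 2 | (2R,5R)-1-[3,5-dimethoxy-4-(triisopropylsilyloxy)benzyl]-2,5-dimethylthiolan-1-ium tetrafluoroborate (sulfide enantiomer to be chosen for the 2R,3S product) | C[C@@H]1CC[C@@H](C)[S+]1Cc1cc(OC)c(O[Si](C(C)C)(C(C)C)C(C)C)c(OC)c1.F[B-](F)(F)F
A7 | alternative 2 | (2R,3S)-5-bromo-3-(tert-butyldimethylsilyloxymethyl)-7-methoxy-2-[3,5-dimethoxy-4-(triisopropylsilyloxy)phenyl]-2,3-dihydrobenzofuran | COc1cc([C@@H]2Oc3c(OC)cc(Br)cc3[C@H]2CO[Si](C)(C)C(C)(C)C)cc(OC)c1O[Si](C(C)C)(C(C)C)C(C)C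
A8 | alternative 3 | 4-bromo-2-{[3,5-dimethoxy-4-(triisopropylsilyloxy)phenyl]ethynyl}-6-methoxyphenol | COc1cc(C#Cc2cc(Br)cc(OC)c2O)cc(OC)c1O[Si](C(C)C)(C(C)C)C(C)C
A9 | alternative 3 | methyl 5-bromo-7-methoxy-2-[3,5-dimethoxy-4-(triisopropylsilyloxy)phenyl]benzofuran-3-carboxylate | COc1cc(-c2oc3c(OC)cc(Br)cc3c2C(=O)OC)cc(OC)c1O[Si](C(C)C)(C(C)C)C(C)C
A10 | alternative 3 | methyl (2R,3S)-5-bromo-7-methoxy-2-[3,5-dimethoxy-4-(triisopropylsilyloxy)phenyl]-2,3-dihydrobenzofuran-3-carboxylate (cis) | COc1cc([C@@H]2Oc3c(OC)cc(Br)cc3[C@@H]2C(=O)OC)cc(OC)c1O[Si](C(C)C)(C(C)C)C(C)C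
A11 | alternative 3 | methyl (2R,3R)-5-bromo-7-methoxy-2-[3,5-dimethoxy-4-(triisopropylsilyloxy)phenyl]-2,3-dihydrobenzofuran-3-carboxylate (trans) | COc1cc([C@@H]2Oc3c(OC)cc(Br)cc3[C@H]2C(=O)OC)cc(OC)c1O[Si](C(C)C)(C(C)C)C(C)C
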